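Numbering (germacrane): ring C1–C10 with C4‑Me (C15), C5=O, C7 (bears C11), C8–O (lactone), C9–O (ester), C10(OH)Me (C14). The lactone ring is C7–C8–O–C12–C11, and C13 is the exocyclic CH2.
Cuts: the C9 O‑acyl bond; C12 (as CO) out of the lactone ring; both C–O bonds at C9/C10 (giving a Z‑C9=C10 alkene); then the single ring C–C bond C7–C8, by an oxy‑Cope transform that re‑links C5 and C10.
Enabling feature: from the C5 ketone, C7–C8 is the β,γ‑bond and the C9/C10 glycol is a latent δ,ε‑alkene, so the ten‑membered ring is a cyclodec‑5‑enone retron. C5–C4–C3–C2–C1–C10 with its two methyl groups is 2,6‑dimethylcyclohexanone.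
Forward order: bought six‑membered ring → cis‑1,2‑dialkenylcyclohexanol → ten‑membered ring (6→10 ring expansion, step 7) → glycol → lactone ring (CO insertion) → ester.
Stereochemistry, part 1: C4 comes from chiral‑base desymmetrisation, a temporary quaternary C10 from ligand‑controlled allylation, and C5 from axial acetylide attack. The chair [3,3] shift turns C5/C10 into C7/C8 and a Z alkene, with the equatorial C4 methyl as conformational lock.
Stereochemistry, part 2: C9/C10 come from OH‑directed syn‑dihydroxylation of that Z‑allylic alcohol; C2′ is bought with (R)‑2‑methylbutanoic acid.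

Key step: step 7

Assumption: the (R,R)‑amide is taken to remove the α‑proton at the (S)‑carbon of meso‑1; if the sense of induction is the opposite, the (S,S)‑amine is used.

Step 1
Reactants: 1 cis‑2,6‑dimethylcyclohexanone
Product: 3 {[(6R)‑2,6‑dimethylcyclohex‑1‑en‑1‑yl]oxy}trimethylsilane, via lithium (6R)‑2,6‑dimethylcyclohex‑1‑en‑1‑olate 2 (not isolated)
Conditions: (R,R)‑bis(1‑phenylethyl)amine, n‑BuLi, THF, 0 °C; then TMSCl and 1, −90 °C
Reagents that add atoms: chlorotrimethylsilane, C[Si](C)(C)Cl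
Why: Enantioselective deprotonation (chiral lithium amide desymmetrisation of a meso ketone with internal silyl quench) removes the α‑proton at the (S)‑carbon, so the surviving methyl‑bearing carbon, the future C4, is left R and cannot epimerise while the ketone is masked as the enol silane.

Step 2
Reactants: 3 {[(6R)‑2,6‑dimethylcyclohex‑1‑en‑1‑yl]oxy}trimethylsilane
Product: 4 (2R,6R)‑2,6‑dimethyl‑2‑(prop‑2‑en‑1‑yl)cyclohexan‑1‑one (methyl groups trans, allyl cis to the C6 methyl)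
Conditions: Pd2(dba)3 (cat.), (R)‑t‑Bu‑PHOX (cat.), diallyl carbonate, TBAT (cat.), THF, 25 °C; chromatography
Reagents that add atoms: diallyl carbonate, C=CCOC(=O)OCC=C
Why: In this asymmetric Tsuji allylation (Pd–PHOX allylic alkylation of the fluoride‑released, regiodefined enolate) the ligand dictates the enolate face and sets the quaternary centre (future C10) R with allyl cis to the untouched C4 methyl, under conditions that do not equilibrate C4, and any C10 epimer is a separable diastereomer.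

Step 3
Reactants: 4 (2R,6R)‑2,6‑dimethyl‑2‑(prop‑2‑en‑1‑yl)cyclohexan‑1‑one
Product: 6 2‑[(1R,3R)‑1,3‑dimethyl‑2‑oxocyclohexyl]acetaldehyde, via (2R,6R)‑2,6‑dimethyl‑2‑[(1,2,4‑trioxolan‑3‑yl)methyl]cyclohexan‑1‑one 5 (not isolated)
Conditions: O3, CH2Cl2, −78 °C; PPh3, −78 °C → rt
Reagents that add atoms: ozone, [O-][O+]=O
Why: Ozonolysis with reductive work‑up cleaves the only alkene to the aldehyde under neutral conditions that leave both stereocentres alone, and no new stereocentre is formed.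

Step 4
Reactants: 6 2‑[(1R,3R)‑1,3‑dimethyl‑2‑oxocyclohexyl]acetaldehyde
Product: 7 (2R,6R)‑2‑[(E)‑2‑{[tert‑butyl(dimethyl)silyl]oxy}ethenyl]‑2,6‑dimethylcyclohexan‑1‑one
Conditions: TBSOTf, Et3N, CH2Cl2, −78 → 0 °C; chromatography
Reagents that add atoms: tert‑butyldimethylsilyl triflate, CC(C)(C)[Si](C)(C)OS(=O)(=O)C(F)(F)F
Why: Soft enolisation (silyl triflate–amine) takes place at the unhindered aldehyde and not at the ketone flanked by a quaternary and a tertiary carbon, the E enol ether should prevail because the quaternary carbon avoids the position cis to the siloxy group, and no stereocentre is formed or touched.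

Step 5
Reactants: 7 (2R,6R)‑2‑[(E)‑2‑{[tert‑butyl(dimethyl)silyl]oxy}ethenyl]‑2,6‑dimethylcyclohexan‑1‑one; 8 1,4‑bis(trimethylsilyl)buta‑1,3‑diyne
Product: 10 (1S,2R,6R)‑2‑[(E)‑2‑{[tert‑butyl(dimethyl)silyl]oxy}ethenyl]‑2,6‑dimethyl‑1‑[4‑(trimethylsilyl)buta‑1,3‑diyn‑1‑yl]cyclohexan‑1‑ol, via lithium 4‑(trimethylsilyl)buta‑1,3‑diyn‑1‑ide 9 (not isolated)
Conditions: 8, MeLi·LiBr, THF, rt; then 7, −78 → −20 °C; aq NH4Cl
Reagents that add atoms: none
Why: In this 1,2‑addition of a lithium acetylide (made by Si–Li exchange), the chair of 7 has C4‑Me and the siloxyvinyl group equatorial and the C10 methyl axial, so the rod‑shaped nucleophile attacks axially, anti to the axial methyl (the behaviour of 2,2,6‑trimethylcyclohexanone), which sets C5 with the diynyl group cis to the siloxyvinyl group and to C4‑Me.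

Step 6
Reactants: 10 (1S,2R,6R)‑diynol
Product: 11 (1R,2R,6R)‑2‑[(E)‑2‑{[tert‑butyl(dimethyl)silyl]oxy}ethenyl]‑2,6‑dimethyl‑1‑[(E)‑4‑(trimethylsilyl)but‑1‑en‑3‑yn‑1‑yl]cyclohexan‑1‑ol
Conditions: LiAlH4, THF, 0 °C → rt; H2O work‑up
Reagents that add atoms: none
Why: Hydroxyl‑directed trans‑hydroalumination (LiAlH4 reduction of a 2,4‑diyn‑1‑ol to the E‑2‑en‑4‑yn‑1‑ol) reduces only the triple bond next to the carbinol and fixes the E geometry, while the silylalkyne, the enol ether and all stereocentres are unaffected (the C1 descriptor changes only because the ranking changes).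

Step 7
Reactants: 11 (1R,2R,6R)‑E‑enynol
Product: 14 (3S,4R,5Z,10R)‑4‑{[tert‑butyl(dimethyl)silyl]oxy}‑6,10‑dimethyl‑3‑[(trimethylsilyl)ethynyl]cyclodec‑5‑en‑1‑one, via potassium alkoxide of 11 12 (not isolated), via ring‑expanded potassium enolate (C5=C6) 13 (not isolated)
Conditions: KH, 18‑crown‑6, THF, 0 °C → rt; AcOH, −78 °C
Reagents that add atoms: none
Why: Deprotonation gives alkoxide 12, whose charge‑accelerated [3,3] shift (anionic oxy‑Cope rearrangement, the classical 1,2‑divinylcyclohexanol → cyclodec‑5‑enone ring expansion) breaks C5–C10 while C7–C8 forms, and enolate 13 is protonated at C6 to 14. The ten‑membered ring is not closed end to end but arises by four‑atom ring expansion of the cyclohexane through a six‑centre chair array C7=C6–C5–C10–C9=C8. In the only unstrained chair of 12, C4‑Me and the siloxyvinyl group are equatorial and the enynyl group and C10‑Me are axial, so the two alkenyl groups are gauche and pre‑organised, whereas the flipped chair would put C4‑Me and the siloxyvinyl group 1,3‑diaxial. In this array C1 is axial and C10‑Me equatorial on the developing C9=C10 bond, which should therefore be Z, and C4 is equatorial at C5 (ring‑trans enolate). The alkynyl group on C7 and the OTBS group on C8 are both equatorial (E,E dienes, chair), which gives the syn C7/C8 pair, and suprafacial transfer from (5R,10R) makes it 7S with C8 in the spatial arrangement of the target (formally R in 14 because of the ranking). The step needs chair over boat and one cyclohexane chair over the other, which the equatorial C4 lock and the slim equatorial substituents secure, and C4 is untouched because the enolate forms regiospecifically towards C6 and is quenched cold.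

Step 8
Reactants: 14 (3S,4R,5Z,10R)‑silyl ether
Product: 15 (3S,4R,5Z,10R)‑3‑ethynyl‑4‑hydroxy‑6,10‑dimethylcyclodec‑5‑en‑1‑one
Conditions: TBAF, AcOH, THF, 0 °C → rt
Reagents that add atoms: none
Why: Fluoride‑mediated desilylation removes the O‑TBS and the C‑TMS group in one operation, and the acetic acid buffer keeps the medium too weakly basic to epimerise C4.

Step 9
Reactants: 15 (3S,4R,5Z,10R)‑3‑ethynyl‑4‑hydroxy‑6,10‑dimethylcyclodec‑5‑en‑1‑one
Product: 17 (2R,6S,7R,8S,9S)‑9‑ethynyl‑6,7,8‑trihydroxy‑2,6‑dimethylcyclodecan‑1‑one, via cyclic C9,C10‑osmate(VI) ester–TMEDA chelate 16 (not isolated)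
Conditions: OsO4, TMEDA, CH2Cl2, −78 °C; then aq Na2SO3, THF, 40 °C
Reagents that add atoms: osmium tetroxide, O=[Os](=O)(=O)=O
Why: In this hydrogen‑bond‑directed syn‑dihydroxylation (OsO4·TMEDA on an allylic alcohol), A1,3 strain across the Z alkene holds H8 in the alkene plane and leaves O8–H on the peripheral face, the reagent is delivered to that face, and suprafacial addition to the Z alkene gives 9R,10S (O8/O9 syn, O9/O10 anti), while the alkyne is inert.

Step 10
Reactants: 17 (2R,6S,7R,8S,9S)‑triol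
Product: 18 9‑O‑deacyl lactone: (4R,7S,8S,9R,10S)‑9,10‑dihydroxy‑5‑oxogermacr‑11(13)‑en‑12,8‑olide
Conditions: PdCl2 (cat.), PPh3 (cat.), SnCl2 (cat.), CO (7 atm), MeCN, 65 °C
Reagents that add atoms: carbon monoxide, [C-]#[O+]
Why: In this Pd‑catalysed cyclocarbonylation of a homopropargylic alcohol, an alkoxycarbonyl‑palladium species at O8 inserts the terminal alkyne syn and is protonolysed to the α‑methylene‑γ‑butyrolactone, five‑ring closure through O8 being preferred to six‑ring closure through O9, and C7 and C8 are retained so the lactone is trans‑fused.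

Step 11
Reactants: 18 9‑O‑deacyl lactone; 19 (R)‑2‑methylbutanoic acid
Product: 21 ineupatorolide A, via O‑[(R)‑2‑methylbutanoyl]‑N,N′‑dicyclohexylisourea 20 (not isolated)
Conditions: 19, DCC, DMAP (cat.), CH2Cl2, 0 °C
Reagents that add atoms: none
Why: In this Steglich esterification only the secondary C9 hydroxyl is acylated, the tertiary C10 hydroxyl being inert, and low temperature with little DMAP keeps C2′ and C4 configurationally intact.

Compound list
1 | cis‑2,6‑dimethylcyclohexanone (meso; commercial cis‑rich mixture, whose racemic trans part only feeds separable diastereomers) | C[C@H]1CCC[C@@H](C)C1=O | starting material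
2 | lithium (6R)‑2,6‑dimethylcyclohex‑1‑en‑1‑olate | C[C@@H]1CCCC(C)=C1[O-].[Li+] | intermediate
3 | {[(6R)‑2,6‑dimethylcyclohex‑1‑en‑1‑yl]oxy}trimethylsilane | C[C@@H]1CCCC(C)=C1O[Si](C)(C)C | intermediate
4 | (2R,6R)‑2,6‑dimethyl‑2‑(prop‑2‑en‑1‑yl)cyclohexan‑1‑one | C[C@@H]1CCC[C@](C)(CC=C)C1=O | intermediate
5 | (2R,6R)‑2,6‑dimethyl‑2‑[(1,2,4‑trioxolan‑3‑yl)methyl]cyclohexan‑1‑one | C[C@@H]1CCC[C@](C)(CC2OCOO2)C1=O | intermediate
6 | 2‑[(1R,3R)‑1,3‑dimethyl‑2‑oxocyclohexyl]acetaldehyde | C[C@@H]1CCC[C@](C)(CC=O)C1=O | intermediate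
7 | (2R,6R)‑2‑[(E)‑2‑{[tert‑butyl(dimethyl)silyl]oxy}ethenyl]‑2,6‑dimethylcyclohexan‑1‑one | C[C@@H]1CCC[C@](C)(/C=C/O[Si](C)(C)C(C)(C)C)C1=O | intermediate
8 | 1,4‑bis(trimethylsilyl)buta‑1,3‑diyne | C[Si](C)(C)C#CC#C[Si](C)(C)C | starting material
9 | lithium 4‑(trimethylsilyl)buta‑1,3‑diyn‑1‑ide | [Li]C#CC#C[Si](C)(C)C | intermediate
10 | (1S,2R,6R)‑2‑[(E)‑2‑(TBSO)ethenyl]‑2,6‑dimethyl‑1‑[4‑(trimethylsilyl)buta‑1,3‑diyn‑1‑yl]cyclohexan‑1‑ol | C[C@@H]1CCC[C@](C)(/C=C/O[Si](C)(C)C(C)(C)C)[C@]1(O)C#CC#C[Si](C)(C)C | intermediate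
11 | (1R,2R,6R)‑2‑[(E)‑2‑(TBSO)ethenyl]‑2,6‑dimethyl‑1‑[(E)‑4‑(trimethylsilyl)but‑1‑en‑3‑yn‑1‑yl]cyclohexan‑1‑ol | C[C@@H]1CCC[C@](C)(/C=C/O[Si](C)(C)C(C)(C)C)[C@]1(O)/C=C/C#C[Si](C)(C)C | intermediate
12 | potassium alkoxide of 11 | C[C@@H]1CCC[C@](C)(/C=C/O[Si](C)(C)C(C)(C)C)[C@]1([O-])/C=C/C#C[Si](C)(C)C.[K+] | intermediate
13 | potassium enolate of 14 (C5=C6, C4 and C7 trans; C9=C10 Z) | C[C@@H]1CCC\C(C)=C/[C@@H](O[Si](C)(C)C(C)(C)C)[C@H](C#C[Si](C)(C)C)\C=C1/[O-].[K+] | intermediate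
14 | (3S,4R,5Z,10R)‑4‑(TBSO)‑6,10‑dimethyl‑3‑[(trimethylsilyl)ethynyl]cyclodec‑5‑en‑1‑one | C[C@@H]1CCC\C(C)=C/[C@@H](O[Si](C)(C)C(C)(C)C)[C@H](C#C[Si](C)(C)C)CC1=O | intermediate
15 | (3S,4R,5Z,10R)‑3‑ethynyl‑4‑hydroxy‑6,10‑dimethylcyclodec‑5‑en‑1‑one | C[C@@H]1CCC\C(C)=C/[C@@H](O)[C@H](C#C)CC1=O | intermediate
16 | cyclic C9,C10‑osmate(VI) ester of 15, TMEDA chelate | C[C@@H]1CCC[C@]2(C)O[Os](=O)(=O)O[C@@H]2[C@@H](O)[C@H](C#C)CC1=O.CN(C)CCN(C)C | intermediate
17 | (2R,6S,7R,8S,9S)‑9‑ethynyl‑6,7,8‑trihydroxy‑2,6‑dimethylcyclodecan‑1‑one | C[C@@H]1CCC[C@](C)(O)[C@H](O)[C@@H](O)[C@H](C#C)CC1=O | intermediate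
18 | (4R,7S,8S,9R,10S)‑9,10‑dihydroxy‑5‑oxogermacr‑11(13)‑en‑12,8‑olide | C=C1C(=O)O[C@@H]2[C@@H](O)[C@@](C)(O)CCC[C@@H](C)C(=O)C[C@@H]12 | intermediate
19 | (R)‑2‑methylbutanoic acid | CC[C@@H](C)C(=O)O | starting material
20 | O‑[(R)‑2‑methylbutanoyl]‑N,N′‑dicyclohexylisourea | CC[C@@H](C)C(=O)OC(=NC1CCCCC1)NC1CCCCC1 | intermediate
21 | ineupatorolide A | C=C1C(=O)O[C@@H]2[C@@H](OC(=O)[C@H](C)CC)[C@@](C)(O)CCC[C@@H](C)C(=O)C[C@@H]12 | target

Total step count: 11. Longest linear sequence: 11 steps (from 1).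

Steps most likely to fail

Step 7. The rearrangement may leak through the ring‑flipped chair or a boat array, which would lose both the chirality transfer and the alkene geometry, or the alkoxide may attack the enol silyl group. The fallback sets out from 3 and returns at 14.
- The allylation of 3 is run with (S)‑t‑Bu‑PHOX, where ligand control and the substrate bias (attack anti to the pseudoaxial C4 methyl) reinforce each other. This gives (2S,6R)‑2‑allyl‑2,6‑dimethylcyclohexan‑1‑one F1.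
- Ozonolysis gives 2‑[(1S,3R)‑1,3‑dimethyl‑2‑oxocyclohexyl]acetaldehyde F2, and silylation as in step 4 gives the (2S,6R)‑E‑siloxyvinyl ketone F3.
- Addition of 9 gives the (2S,6R)‑diynol F4 as either C1 epimer, and LiAlH4 gives the (2S,6R)‑E‑enynol F5.
- Both carbinol epimers can reach only chair arrays in which C1 is equatorial at C10. The anionic oxy‑Cope step is therefore stereoconvergent and should give the 5E isomer of 14, (3S,4R,5E,10R)‑cyclodecenone F6, with the same C4, C7 and C8 centres.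
- A strain‑releasing E→Z isomerisation by reversible thiyl‑radical addition ((PhS)2 cat., hν, benzene, as known for trisubstituted E alkenes in medium rings such as caryophyllene) then returns to 14.

Step 4. E/Z control in the enol silylation may be poor, or the 1,4‑keto aldehyde may cyclise under the silyl triflate. The fallback sets out from 6 and returns at 17. It replaces oxygen at C8 by sulfur, whose E‑vinyl derivative is reliably accessible, and relays the stereochemistry by a second sigmatropic shift.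
- PhSH/BF3·OEt2 converts 6 into (2R,6R)‑2‑[2,2‑bis(phenylsulfanyl)ethyl]‑2,6‑dimethylcyclohexan‑1‑one F7.
- Copper(I) triflate/i‑Pr2NEt eliminates thiophenol to give (2R,6R)‑2,6‑dimethyl‑2‑[(E)‑2‑(phenylsulfanyl)ethenyl]cyclohexan‑1‑one F8.
- Addition of 9 gives the (1S,2R,6R)‑diynol F9, LiAlH4 gives the (1R,2R,6R)‑silyl enynol F10, and K2CO3/MeOH gives the terminal enynol F11.
- KHMDS/18‑crown‑6 triggers the same chair oxy‑Cope shift to the (5Z)‑3‑ethynyl‑6,10‑dimethyl‑4‑(phenylsulfanyl)cyclodec‑5‑en‑1‑one F12.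
- mCPBA at −78 °C gives the sulfoxide F13.
- P(OMe)3 in MeOH drives the Mislow–Evans [2,3] shift, which passes oxygen suprafacially from C8 to C10 on the peripheral face with H8 in the alkene plane. This gives (3R,4E,6S,10R)‑3‑ethynyl‑6‑hydroxy‑6,10‑dimethylcyclodec‑4‑en‑1‑one F14 with the target's C10 and an E‑C8=C9 alkene.
- Upjohn dihydroxylation from the peripheral face then gives 17. Attack follows the empirical anti rule for allylic alcohols at C10, and H7 lies in the alkene plane at C7.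

Step 2. Ligand control and substrate bias are mismatched, so facial selectivity at C10 relative to C4 may be poor. The fallback sets out from 1 and returns at 4. It gives up kinetic control of C4 and uses its lability instead.
- 1 is converted (NaHMDS, allyl chloroformate) into racemic allyl 2,6‑dimethylcyclohex‑1‑en‑1‑yl carbonate F15.
- Decarboxylative allylation with Pd/(R)‑t‑Bu‑PHOX sets only C10 and gives 4 together with its C6 epimer (2R,6S)‑2‑allyl‑2,6‑dimethylcyclohexan‑1‑one F16.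
- The two are separated, and F16 is re‑equilibrated at C6 with DBU and recycled to 4.

Further compounds
F1 | step 7 | (2S,6R)‑2‑allyl‑2,6‑dimethylcyclohexan‑1‑one | C[C@@H]1CCC[C@@](C)(CC=C)C1=O
F2 | step 7 | 2‑[(1S,3R)‑1,3‑dimethyl‑2‑oxocyclohexyl]acetaldehyde | C[C@@H]1CCC[C@@](C)(CC=O)C1=O
F3 | step 7 | (2S,6R)‑2‑[(E)‑2‑(TBSO)ethenyl]‑2,6‑dimethylcyclohexan‑1‑one | C[C@@H]1CCC[C@@](C)(/C=C/O[Si](C)(C)C(C)(C)C)C1=O
F4 | step 7 | (2S,6R)‑2‑[(E)‑2‑(TBSO)ethenyl]‑2,6‑dimethyl‑1‑[4‑(trimethylsilyl)buta‑1,3‑diyn‑1‑yl]cyclohexan‑1‑ol (C1 epimers) | C[C@@H]1CCC[C@@](C)(/C=C/O[Si](C)(C)C(C)(C)C)C1(O)C#CC#C[Si](C)(C)C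
F5 | step 7 | (2S,6R)‑2‑[(E)‑2‑(TBSO)ethenyl]‑2,6‑dimethyl‑1‑[(E)‑4‑(trimethylsilyl)but‑1‑en‑3‑yn‑1‑yl]cyclohexan‑1‑ol (C1 epimers) | C[C@@H]1CCC[C@@](C)(/C=C/O[Si](C)(C)C(C)(C)C)C1(O)/C=C/C#C[Si](C)(C)C
F6 | step 7 | (3S,4R,5E,10R)‑4‑(TBSO)‑6,10‑dimethyl‑3‑[(trimethylsilyl)ethynyl]cyclodec‑5‑en‑1‑one | C[C@@H]1CCC/C(C)=C/[C@@H](O[Si](C)(C)C(C)(C)C)[C@H](C#C[Si](C)(C)C)CC1=O
F7 | step 4 | (2R,6R)‑2‑[2,2‑bis(phenylsulfanyl)ethyl]‑2,6‑dimethylcyclohexan‑1‑one | C[C@@H]1CCC[C@](C)(CC(Sc2ccccc2)Sc2ccccc2)C1=O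
F8 | step 4 | (2R,6R)‑2,6‑dimethyl‑2‑[(E)‑2‑(phenylsulfanyl)ethenyl]cyclohexan‑1‑one | C[C@@H]1CCC[C@](C)(/C=C/Sc2ccccc2)C1=O
F9 | step 4 | (1S,2R,6R)‑2,6‑dimethyl‑2‑[(E)‑2‑(phenylsulfanyl)ethenyl]‑1‑[4‑(trimethylsilyl)buta‑1,3‑diyn‑1‑yl]cyclohexan‑1‑ol | C[C@@H]1CCC[C@](C)(/C=C/Sc2ccccc2)[C@]1(O)C#CC#C[Si](C)(C)C
F10 | step 4 | (1R,2R,6R)‑2,6‑dimethyl‑2‑[(E)‑2‑(phenylsulfanyl)ethenyl]‑1‑[(E)‑4‑(trimethylsilyl)but‑1‑en‑3‑yn‑1‑yl]cyclohexan‑1‑ol | C[C@@H]1CCC[C@](C)(/C=C/Sc2ccccc2)[C@]1(O)/C=C/C#C[Si](C)(C)C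
F11 | step 4 | (1R,2R,6R)‑1‑[(E)‑but‑1‑en‑3‑yn‑1‑yl]‑2,6‑dimethyl‑2‑[(E)‑2‑(phenylsulfanyl)ethenyl]cyclohexan‑1‑ol | C[C@@H]1CCC[C@](C)(/C=C/Sc2ccccc2)[C@]1(O)/C=C/C#C
F12 | step 4 | (5Z)‑3‑ethynyl‑6,10‑dimethyl‑4‑(phenylsulfanyl)cyclodec‑5‑en‑1‑one (C4, C7, C8 arranged as in 14) | C[C@@H]1CCC\C(C)=C/[C@@H](Sc2ccccc2)[C@H](C#C)CC1=O
F13 | step 4 | sulfoxide of F12 (either configuration at sulfur) | C[C@@H]1CCC\C(C)=C/[C@@H](S(=O)c2ccccc2)[C@H](C#C)CC1=O
F14 | step 4 | (3R,4E,6S,10R)‑3‑ethynyl‑6‑hydroxy‑6,10‑dimethylcyclodec‑4‑en‑1‑one | C[C@@H]1CCC[C@](C)(O)/C=C/[C@H](C#C)CC1=O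
F15 | step 2 | allyl 2,6‑dimethylcyclohex‑1‑en‑1‑yl carbonate (racemic) | C=CCOC(=O)OC1=C(C)CCCC1C
F16 | step 2 | (2R,6S)‑2‑allyl‑2,6‑dimethylcyclohexan‑1‑one | C[C@H]1CCC[C@](C)(CC=C)C1=O
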